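A direct plan would grow the open C1–C9 chain from ethyl (S)-lactate A1 by crotylboration, cross-metathesis with methacrolein A2 and an auxiliary anti-aldol to the dihydroxy alkene imide A3. It would then close the pyran and the lactone in one flask (directed epoxidation, 6-endo epoxide opening, acyl transfer) to the bicyclic diol A4, and finish through the phosphonoacetate A5 by a Z-selective olefination with 2-oxooctanal A6.
Its weakest steps would be:
- the cross-metathesis, because a branched allylic olefin and a 1,1-disubstituted enal would couple slowly;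
- the one-flask epoxidation, ring opening and lactonisation, because face selection and 6-endo against 5-exo opening would have to hold unchecked;
- the final olefination, because base and an unstable keto aldehyde would meet a β-acetoxy lactone and an isomerisable Z-enedione.

The route rests on reading C4a (the fully substituted carbon shared by rings A and B), its methyl, O5 and C4 as one molecule of (R)-lactic acid, and on cutting ring B at C4a–C8a and C3–C4 and ring A at O5–C6. The key step joins the pivalaldehyde acetal of this acid to a five-carbon aldehyde and a propanoyl group in one flask: an aldol sets C4a and C8a, and a Dieckmann closure turns the acetal carbonyl into C4, closes the lactone first and frees the C4a alkoxide. That oxygen later closes the pyran on a vinyl group; one hydrogenation sets C3 and C4. No cross-metathesis, epoxide cascade or late olefination remains.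

Key step: step 6

Remark: atom labels (O1, C2–C4, C4a, O5, C6–C8, C8a) are those of the pyrano[3,2-b]pyran-2-one core; ring B is the lactone and ring A the tetrahydropyran. (R)-Lactic acid and 2-hexylfuran are assumed to be commercial.

**Step 1**
Reactants: 1 (4R)-4-benzyl-3-propanoyl-1,3-oxazolidin-2-one; 2 acrolein
Product: 5 (4R)-4-benzyl-3-[(2R,3S)-3-hydroxy-2-methylpent-4-enoyl]-1,3-oxazolidin-2-one, via dibutylboron Z-enolate 3 (not isolated), via boron aldolate 4 (not isolated)
Conditions: n-Bu2BOTf (1.1 equiv), Et3N (1.3 equiv), CH2Cl2, 0 °C; 2 (1.5 equiv), −78 → 0 °C; pH 7 buffer, MeOH, 30% H2O2, 0 °C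
Reagents that add atoms: none
Why: In the Evans syn-aldol the Z-boron enolate reacts through a Zimmerman–Traxler chair on the face away from the benzyl group, which should set 2R (future C8) and 3S (future C7) in the syn relation the target needs.

**Step 2**
Reactants: 5 (4R)-4-benzyl-3-[(2R,3S)-3-hydroxy-2-methylpent-4-enoyl]-1,3-oxazolidin-2-one
Product: 6 (4R)-4-benzyl-3-[(2R,3S)-3-(tert-butyldimethylsilyloxy)-2-methylpent-4-enoyl]-1,3-oxazolidin-2-one
Conditions: TBSOTf (1.2 equiv), 2,6-lutidine (2 equiv), CH2Cl2, 0 °C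
Reagents that add atoms: tert-butyldimethylsilyl trifluoromethanesulfonate (TBSOTf), CC(C)(C)[Si](C)(C)OS(=O)(=O)C(F)(F)F
Why: Silyl triflate silylation of the secondary carbinol gives an ether that should outlast the lithium amide bases, Hg(OCOCF3)2 and hydrogenation and can later be removed without base.

**Step 3**
Reactants: 6 (4R)-4-benzyl-3-[(2R,3S)-3-(tert-butyldimethylsilyloxy)-2-methylpent-4-enoyl]-1,3-oxazolidin-2-one
Product: 7 (2S,3S)-3-(tert-butyldimethylsilyloxy)-2-methylpent-4-en-1-ol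
Conditions: LiBH4 (1.5 equiv), THF, 0 °C → rt
Reagents that add atoms: none
Why: Reductive cleavage of the N-acyl oxazolidinone at the exocyclic carbonyl gives the primary alcohol and returns the auxiliary without touching the α-stereocentre.

**Step 4**
Reactants: 7 (2S,3S)-3-(tert-butyldimethylsilyloxy)-2-methylpent-4-en-1-ol
Product: 8 (2R,3S)-3-(tert-butyldimethylsilyloxy)-2-methylpent-4-enal
Conditions: Dess–Martin periodinane (1.3 equiv), CH2Cl2, 0 °C → rt; used at once
Reagents that add atoms: none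
Why: Dess–Martin oxidation under neutral conditions should give the α-branched β-silyloxy aldehyde without epimerisation or β-elimination.

**Step 5**
Reactants: 9 (R)-lactic acid; 10 pivalaldehyde
Product: 11 (2R,5R)-2-tert-butyl-5-methyl-1,3-dioxolan-4-one
Conditions: 10 (1.3 equiv), p-TsOH·H2O (cat.), H2SO4 (trace), pentane, reflux with water separator; crystallisation from pentane at −78 °C
Reagents that add atoms: none
Why: Acid-catalysed acetalisation with azeotropic removal of water should give mainly the cis-dioxolanone, purified by crystallisation, whose acetal carbon stores the chirality of the lactic centre for its later regeneration.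

**Step 6 (key step)**
Reactants: 11 (2R,5R)-2-tert-butyl-5-methyl-1,3-dioxolan-4-one; 8 (2R,3S)-3-(tert-butyldimethylsilyloxy)-2-methylpent-4-enal
Product: 17 (5S,6S)-6-[(2S,3S)-3-(tert-butyldimethylsilyloxy)pent-4-en-2-yl]-4,5-dihydroxy-3,5-dimethyl-5,6-dihydro-2H-pyran-2-one, via lithium enolate 12 (not isolated), via lithium aldolate 13 (not isolated), via propanoate ester 14 (not isolated), via hemiacetal alkoxide 15 (not isolated), via dilithium salt 16 (not isolated)
Conditions: 11 (1.15 equiv), LiN(i-Pr)2 (1.1 equiv), THF, −78 °C; 8 (1.0 equiv), −78 °C, 1 h; (EtCO)2O (1.1 equiv), −78 → −40 °C; LiN(SiMe3)2 (3 equiv), −78 → −20 °C, 2 h; AcOH (6 equiv), −78 °C, pH 4 buffer; crude product used directly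
Reagents that add atoms: propanoic anhydride, CCC(=O)OC(=O)CC
Why: LiN(i-Pr)2 gives the planar enolate 12, which should add to 8 on the face away from the tert-butyl group (regenerating the lactic centre as the fully substituted C4a) through a lithium-bridged chair in which the aldehyde chain points away from the dioxolanone ring, so that C8 lies anti to C4 and the new oxygen anti to O5 (8aS); the aldolate 13 is trapped as the propanoate 14. LiN(SiMe3)2 then forms the ester enolate, whose C3 attacks the acetal-activated carbonyl (future C4) in a 6-exo-trig Dieckmann closure of ring B; the adduct expels the acetal oxygen (15), loses pivalaldehyde and rests as the enolate alkoxide 16. The closest known reaction types are aldol additions of 2-tert-butyl-1,3-dioxolan-4-one enolates (self-regeneration of stereocentres), acylation of lithium aldolates in the flask, Claisen acylation of ester enolates by 1,3-dioxolan-4-ones and Dieckmann closure of β-acyloxy esters to 4-hydroxy-5,6-dihydropyran-2-ones. C8 and C7 are carried unchanged from 8 because the aldol and the acylation run below −40 °C, and C3/C4 stay flat for step 8. The step needs control of topicity at C8a, which the exo chair at the fully substituted enolate carbon should secure. It also needs the δ-lactone to survive the freed C4a alkoxide, which is secured because the lactone exists as its enolate until the acidic quench, so no five-membered tetronic acid should form.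

**Step 7**
Reactants: 17 (5S,6S)-6-[(2S,3S)-3-(tert-butyldimethylsilyloxy)pent-4-en-2-yl]-4,5-dihydroxy-3,5-dimethyl-5,6-dihydro-2H-pyran-2-one
Product: 19 (4aS,6S,7R,8S,8aS)-7-(tert-butyldimethylsilyloxy)-4-hydroxy-3,4a,6,8-tetramethyl-4a,7,8,8a-tetrahydropyrano[3,2-b]pyran-2(6H)-one, via alkylmercury trifluoroacetate 18 (not isolated)
Conditions: Hg(OCOCF3)2 (2.2 equiv), THF, 0 °C → rt, 8 h; then 3 M NaOH, NaBH4 (4 equiv), 0 °C; aqueous work-up at pH 4; mercury removed on Celite and a thiol resin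
Reagents that add atoms: none
Why: In this intramolecular oxymercuration–demercuration the C4a hydroxyl adds Markovnikov to the vinyl group in a 6-exo chair (ring A, bond O5–C6) under reversible conditions, and since an axial CH2Hg at C6 would clash 1,3-diaxially with the axial C4a methyl, the equatorial 6R ether should form before NaBH4 turns CH2Hg into the C6 methyl.

**Step 8**
Reactants: 19 (4aS,6S,7R,8S,8aS)-7-(tert-butyldimethylsilyloxy)-4-hydroxy-3,4a,6,8-tetramethyl-4a,7,8,8a-tetrahydropyrano[3,2-b]pyran-2(6H)-one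
Product: 20 (3R,4S,4aR,6S,7R,8S,8aS)-7-(tert-butyldimethylsilyloxy)-4-hydroxy-3,4a,6,8-tetramethylhexahydropyrano[3,2-b]pyran-2(3H)-one
Conditions: H2 (60 bar), Raney Ni (W-2), EtOAc, 40 °C, 24 h
Reagents that add atoms: none
Why: Heterogeneous hydrogenation of a 3-alkyl-4-hydroxy-5,6-dihydropyran-2-one (a reaction type known to give all-cis β-hydroxy δ-lactones) should deliver both hydrogens to the face of ring B opposite the axial C4a methyl, setting 3R and 4S in one event with the C3 methyl, the C4 oxygen and the C4a methyl all cis.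

**Step 9**
Reactants: 20 (3R,4S,4aR,6S,7R,8S,8aS)-7-(tert-butyldimethylsilyloxy)-4-hydroxy-3,4a,6,8-tetramethylhexahydropyrano[3,2-b]pyran-2(3H)-one
Product: 21 (3R,4S,4aS,6S,7R,8S,8aS)-7-(tert-butyldimethylsilyloxy)-3,4a,6,8-tetramethyl-2-oxooctahydropyrano[3,2-b]pyran-4-yl acetate
Conditions: Ac2O (5 equiv), DMAP (0.3 equiv), pyridine, 40 °C
Reagents that add atoms: acetic anhydride, CC(=O)OC(C)=O
Why: DMAP-catalysed acetylation of the hindered C4 hydroxyl proceeds with retention and needs no site selection because C7 is still silylated.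

**Step 10**
Reactants: 21 (3R,4S,4aS,6S,7R,8S,8aS)-7-(tert-butyldimethylsilyloxy)-3,4a,6,8-tetramethyl-2-oxooctahydropyrano[3,2-b]pyran-4-yl acetate
Product: 22 (3R,4S,4aS,6S,7R,8R,8aS)-7-hydroxy-3,4a,6,8-tetramethyl-2-oxooctahydropyrano[3,2-b]pyran-4-yl acetate
Conditions: HF·pyridine, THF/pyridine, 0 °C → rt
Reagents that add atoms: none
Why: Desilylation with buffered hydrogen fluoride frees the C7 hydroxyl and should leave the acetate and the lactone untouched, whereas a basic fluoride source could eliminate the β-acetoxy group.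

**Step 11**
Reactants: 23 2-hexylfuran
Product: 25 (2Z)-4-oxodec-2-enoic acid, via (2Z)-4-oxodec-2-enal 24 (not isolated)
Conditions: NaClO2 (3 equiv), NaH2PO4 (3 equiv), t-BuOH/H2O (5:1), rt, dark; extraction at pH 3, no chromatography; kept as its ring tautomer 5-hexyl-5-hydroxyfuran-2(5H)-one
Reagents that add atoms: sodium chlorite, [Na+].[O-]Cl=O
Why: Chlorite oxidation opens the 2-alkylfuran to the cis keto enal and oxidises it on to the acid (Pinnick stage), so the Z geometry is inherited from the furan ring and not made by an olefination.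

**Step 12**
Reactants: 22 (3R,4S,4aS,6S,7R,8R,8aS)-7-hydroxy-3,4a,6,8-tetramethyl-2-oxooctahydropyrano[3,2-b]pyran-4-yl acetate; 25 (2Z)-4-oxodec-2-enoic acid
Product: 27 botcinin J, via O-acylisourea 26 (not isolated)
Conditions: 25 (1.5 equiv), i-PrN=C=N-i-Pr (2 equiv), 4-(dimethylamino)pyridinium 4-toluenesulfonate (0.3 equiv), CH2Cl2, 0 °C, dark; neutral silica, no amines
Reagents that add atoms: none
Why: Buffered carbodiimide (Steglich-type) esterification should acylate the equatorial C7 hydroxyl through the open-chain activated acid with retention at C7, while low temperature, the absence of free nucleophilic base and darkness guard the Z-enedione.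

**Compound list**
1 | (4R)-4-benzyl-3-propanoyl-1,3-oxazolidin-2-one | CCC(=O)N1[C@H](Cc2ccccc2)COC1=O | starting material
2 | acrolein (prop-2-enal) | C=CC=O | starting material
3 | dibutylboron Z-enolate of 1 | C/C=C(\OB(CCCC)CCCC)N1[C@H](Cc2ccccc2)COC1=O | intermediate
4 | dibutylboron aldolate of 5 | C=C[C@H](OB(CCCC)CCCC)[C@@H](C)C(=O)N1[C@H](Cc2ccccc2)COC1=O | intermediate
5 | (4R)-4-benzyl-3-[(2R,3S)-3-hydroxy-2-methylpent-4-enoyl]-1,3-oxazolidin-2-one | C=C[C@H](O)[C@@H](C)C(=O)N1[C@H](Cc2ccccc2)COC1=O | intermediate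
6 | (4R)-4-benzyl-3-[(2R,3S)-3-(tert-butyldimethylsilyloxy)-2-methylpent-4-enoyl]-1,3-oxazolidin-2-one | C=C[C@H](O[Si](C)(C)C(C)(C)C)[C@@H](C)C(=O)N1[C@H](Cc2ccccc2)COC1=O | intermediate
7 | (2S,3S)-3-(tert-butyldimethylsilyloxy)-2-methylpent-4-en-1-ol | C=C[C@H](O[Si](C)(C)C(C)(C)C)[C@@H](C)CO | intermediate
8 | (2R,3S)-3-(tert-butyldimethylsilyloxy)-2-methylpent-4-enal | C=C[C@H](O[Si](C)(C)C(C)(C)C)[C@@H](C)C=O | intermediate
9 | (R)-lactic acid | C[C@@H](O)C(=O)O | starting material
10 | pivalaldehyde (2,2-dimethylpropanal) | CC(C)(C)C=O | starting material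
11 | (2R,5R)-2-tert-butyl-5-methyl-1,3-dioxolan-4-one (cis) | C[C@H]1O[C@@H](C(C)(C)C)OC1=O | intermediate
12 | lithium enolate of 11, lithium (2R)-2-tert-butyl-5-methyl-1,3-dioxol-4-olate | CC1=C(O[Li])O[C@H](C(C)(C)C)O1 | intermediate
13 | lithium aldolate, lithium (1S,2S,3S)-1-[(2R,4S)-2-tert-butyl-4-methyl-5-oxo-1,3-dioxolan-4-yl]-3-(tert-butyldimethylsilyloxy)-2-methylpent-4-en-1-olate | C=C[C@H](O[Si](C)(C)C(C)(C)C)[C@@H](C)[C@H](O[Li])[C@]1(C)O[C@@H](C(C)(C)C)OC1=O | intermediate
14 | (1S,2S,3S)-1-[(2R,4S)-2-tert-butyl-4-methyl-5-oxo-1,3-dioxolan-4-yl]-3-(tert-butyldimethylsilyloxy)-2-methylpent-4-en-1-yl propanoate | C=C[C@H](O[Si](C)(C)C(C)(C)C)[C@@H](C)[C@H](OC(=O)CC)[C@]1(C)O[C@@H](C(C)(C)C)OC1=O | intermediate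
15 | lithium alkoxide of the pivalaldehyde hemiacetal at O5 of the ring-closed β-keto lactone (C3 not defined) | C=C[C@H](O[Si](C)(C)C(C)(C)C)[C@@H](C)[C@@H]1OC(=O)C(C)C(=O)[C@@]1(C)O[C@@H](C(C)(C)C)O[Li] | intermediate
16 | dilithium salt of 17 (C4 enolate and C4a alkoxide) | C=C[C@H](O[Si](C)(C)C(C)(C)C)[C@@H](C)[C@@H]1OC(=O)C(C)=C(O[Li])[C@@]1(C)O[Li] | intermediate
17 | (5S,6S)-6-[(2S,3S)-3-(tert-butyldimethylsilyloxy)pent-4-en-2-yl]-4,5-dihydroxy-3,5-dimethyl-5,6-dihydro-2H-pyran-2-one | C=C[C@H](O[Si](C)(C)C(C)(C)C)[C@@H](C)[C@@H]1OC(=O)C(C)=C(O)[C@@]1(C)O | intermediate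
18 | alkylmercury trifluoroacetate, the 6-(trifluoroacetoxymercuriomethyl) analogue of 19 lacking the C6 methyl | CC(C)(C)[Si](C)(C)O[C@@H]1[C@@H](C)[C@@H]2OC(=O)C(C)=C(O)[C@@]2(C)O[C@H]1C[Hg]OC(=O)C(F)(F)F | intermediate
19 | (4aS,6S,7R,8S,8aS)-7-(tert-butyldimethylsilyloxy)-4-hydroxy-3,4a,6,8-tetramethyl-4a,7,8,8a-tetrahydropyrano[3,2-b]pyran-2(6H)-one | CC(C)(C)[Si](C)(C)O[C@@H]1[C@@H](C)[C@@H]2OC(=O)C(C)=C(O)[C@@]2(C)O[C@H]1C | intermediate
20 | (3R,4S,4aR,6S,7R,8S,8aS)-7-(tert-butyldimethylsilyloxy)-4-hydroxy-3,4a,6,8-tetramethylhexahydropyrano[3,2-b]pyran-2(3H)-one | CC(C)(C)[Si](C)(C)O[C@@H]1[C@@H](C)[C@@H]2OC(=O)[C@H](C)[C@H](O)[C@@]2(C)O[C@H]1C | intermediate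
21 | (3R,4S,4aS,6S,7R,8S,8aS)-7-(tert-butyldimethylsilyloxy)-3,4a,6,8-tetramethyl-2-oxooctahydropyrano[3,2-b]pyran-4-yl acetate | CC(C)(C)[Si](C)(C)O[C@@H]1[C@@H](C)[C@@H]2OC(=O)[C@H](C)[C@H](OC(C)=O)[C@@]2(C)O[C@H]1C | intermediate
22 | (3R,4S,4aS,6S,7R,8R,8aS)-7-hydroxy-3,4a,6,8-tetramethyl-2-oxooctahydropyrano[3,2-b]pyran-4-yl acetate | O[C@@H]1[C@@H](C)[C@@H]2OC(=O)[C@H](C)[C@H](OC(C)=O)[C@@]2(C)O[C@H]1C | intermediate
23 | 2-hexylfuran | CCCCCCc1ccco1 | starting material
24 | (2Z)-4-oxodec-2-enal | CCCCCCC(=O)/C=C\C=O | intermediate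
25 | (2Z)-4-oxodec-2-enoic acid (ring tautomer: 5-hexyl-5-hydroxyfuran-2(5H)-one) | CCCCCCC(=O)/C=C\C(=O)O | intermediate
26 | O-acylisourea of 25 from N,N'-diisopropylcarbodiimide | CCCCCCC(=O)/C=C\C(=O)OC(=NC(C)C)NC(C)C | intermediate
27 | botcinin J, (3R,4S,4aS,6S,7R,8R,8aS)-4-acetoxy-3,4a,6,8-tetramethyl-2-oxooctahydropyrano[3,2-b]pyran-7-yl (2Z)-4-oxodec-2-enoate | CCCCCCC(=O)/C=C\C(=O)O[C@@H]1[C@@H](C)[C@@H]2OC(=O)[C@H](C)[C@H](OC(C)=O)[C@@]2(C)O[C@H]1C | target

**Step count and risks**
Total step count: 12. Longest linear sequence: 10 (steps 1–4, 6–10 and 12).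

Steps most likely to fail:

1. Step 6. The aldehyde may add through the other relative topicity, or the aldolate may revert before it is acylated, so that C8a is not controlled and the wrong epimer enters the ring closure. The fallback sets out from 11 and 8 and comes back at 17. The aldol is quenched with aqueous NH4Cl instead of the anhydride and gives the free aldol adduct F1 as both C8a epimers. Dess–Martin periodinane gives the ketone F2. A Corey–Bakshi–Shibata reduction ((R)-2-methyl-CBS-oxazaborolidine, catecholborane, toluene, −78 °C) should set the (1S)-carbinol F3 under reagent control. Propanoyl chloride, pyridine and DMAP give 14, which is isolated, purified and closed separately with LiN(SiMe3)2 to 17.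

2. Step 8. The crowded tetrasubstituted enol may take up hydrogen too slowly, or be reduced through its keto tautomer with loss of control at C3. The fallback sets out from 19 and comes back at 20. NaBH4 in AcOH/THF at −20 °C reduces the keto tautomer from the face opposite the axial C4a methyl to the β-hydroxy lactone F4 as a mixture at C3. Its dianion (LiN(i-Pr)2, 2.2 equiv, THF, −78 °C) is then protonated kinetically with AcOH on the same open face, which should place the C3 methyl cis to the C4 oxygen and give 20.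

3. Step 12. The acid may be acylated through its ring (lactol) tautomer to a pseudo-ester, or the Z-enedione may isomerise to E under the nucleophilic catalyst. The fallback sets out from 22 and comes back at 27. Non-1-yn-3-ol is silylated (Et3SiCl, imidazole) to triethyl(non-1-yn-3-yloxy)silane F5 and carboxylated (n-BuLi, then CO2) to 4-(triethylsilyloxy)dec-2-ynoic acid F6. Esterification of 22 with F6 (N,N'-diisopropylcarbodiimide, DMAP) gives the alkynoate F7, a mixture at the side-chain carbinol that is of no consequence. Jones reagent (CrO3, H2SO4, acetone, 0 °C) removes the silyl group and oxidises the carbinol to the ynone ester F8. Semi-hydrogenation (H2, Pd/CaCO3 poisoned with Pb(OAc)2, EtOAc) adds hydrogen cis and gives 27.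

**Further compounds**
F1 | step 6 | (2R,5S)-2-tert-butyl-5-[(2S,3S)-3-(tert-butyldimethylsilyloxy)-1-hydroxy-2-methylpent-4-en-1-yl]-5-methyl-1,3-dioxolan-4-one, both epimers at the carbinol | C=C[C@H](O[Si](C)(C)C(C)(C)C)[C@@H](C)C(O)[C@]1(C)O[C@@H](C(C)(C)C)OC1=O
F2 | step 6 | (2R,5S)-2-tert-butyl-5-[(2R,3S)-3-(tert-butyldimethylsilyloxy)-2-methylpent-4-enoyl]-5-methyl-1,3-dioxolan-4-one | C=C[C@H](O[Si](C)(C)C(C)(C)C)[C@@H](C)C(=O)[C@]1(C)O[C@@H](C(C)(C)C)OC1=O
F3 | step 6 | (2R,5S)-2-tert-butyl-5-[(1S,2S,3S)-3-(tert-butyldimethylsilyloxy)-1-hydroxy-2-methylpent-4-en-1-yl]-5-methyl-1,3-dioxolan-4-one | C=C[C@H](O[Si](C)(C)C(C)(C)C)[C@@H](C)[C@H](O)[C@]1(C)O[C@@H](C(C)(C)C)OC1=O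
F4 | step 8 | (4S,4aR,6S,7R,8S,8aS)-7-(tert-butyldimethylsilyloxy)-4-hydroxy-3,4a,6,8-tetramethylhexahydropyrano[3,2-b]pyran-2(3H)-one, both epimers at C3 | CC(C)(C)[Si](C)(C)O[C@@H]1[C@@H](C)[C@@H]2OC(=O)C(C)[C@H](O)[C@@]2(C)O[C@H]1C
F5 | step 12 | triethyl(non-1-yn-3-yloxy)silane (racemic) | CCCCCCC(O[Si](CC)(CC)CC)C#C
F6 | step 12 | 4-(triethylsilyloxy)dec-2-ynoic acid (racemic) | CCCCCCC(O[Si](CC)(CC)CC)C#CC(=O)O
F7 | step 12 | (3R,4S,4aS,6S,7R,8R,8aS)-4-acetoxy-3,4a,6,8-tetramethyl-2-oxooctahydropyrano[3,2-b]pyran-7-yl 4-(triethylsilyloxy)dec-2-ynoate, both epimers at the side-chain carbinol | CCCCCCC(O[Si](CC)(CC)CC)C#CC(=O)O[C@@H]1[C@@H](C)[C@@H]2OC(=O)[C@H](C)[C@H](OC(C)=O)[C@@]2(C)O[C@H]1C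
F8 | step 12 | (3R,4S,4aS,6S,7R,8R,8aS)-4-acetoxy-3,4a,6,8-tetramethyl-2-oxooctahydropyrano[3,2-b]pyran-7-yl 4-oxodec-2-ynoate | CCCCCCC(=O)C#CC(=O)O[C@@H]1[C@@H](C)[C@@H]2OC(=O)[C@H](C)[C@H](OC(C)=O)[C@@]2(C)O[C@H]1C
A1 | direct plan | ethyl (S)-lactate | C[C@H](O)C(=O)OCC
A2 | direct plan | methacrolein | C=C(C)C=O
A3 | direct plan | (4S)-4-benzyl-3-[(2R,3S,4E,6S,7R,8S)-3,7-dihydroxy-2,4,6-trimethyl-8-(triethylsilyloxy)non-4-enoyl]-1,3-oxazolidin-2-one | C[C@H](O[Si](CC)(CC)CC)[C@H](O)[C@@H](C)/C=C(\C)[C@@H](O)[C@@H](C)C(=O)N1[C@@H](Cc2ccccc2)COC1=O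
A4 | direct plan | (3R,4S,4aR,6S,7R,8R,8aS)-4,7-dihydroxy-3,4a,6,8-tetramethylhexahydropyrano[3,2-b]pyran-2(3H)-one | O[C@@H]1[C@@H](C)[C@@H]2OC(=O)[C@H](C)[C@H](O)[C@@]2(C)O[C@H]1C
A5 | direct plan | (3R,4S,4aS,6S,7R,8R,8aS)-4-acetoxy-3,4a,6,8-tetramethyl-2-oxooctahydropyrano[3,2-b]pyran-7-yl bis(2,2,2-trifluoroethyl)phosphonoacetate | O=C(CP(=O)(OCC(F)(F)F)OCC(F)(F)F)O[C@@H]1[C@@H](C)[C@@H]2OC(=O)[C@H](C)[C@H](OC(C)=O)[C@@]2(C)O[C@H]1C
A6 | direct plan | 2-oxooctanal | CCCCCCC(=O)C=O
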